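## Analysis of the target

The target 15 is a depside: two benzene rings joined through one aryl ester, with no stereocentre. Ring A is a 2-hydroxy-4-methoxy-6-heptylbenzoyl unit, and ring B is a 2-hydroxy-6-heptylbenzoic acid whose C4 oxygen carries the ring A acyl group. Both rings are 5-heptylresorcinol units that differ only in what sits on the oxygens (methyl and hydrogen in ring A, acyl and hydrogen in ring B) and in the state of the carboxyl carbon (ester in ring A, free acid in ring B). Each carbonyl carbon has two ortho substituents, which makes the ester slow to form and slow to cleave; it is still an aryl ester and will not survive hydroxide, alkoxide or hydride. The free acid of ring B is an electron-rich salicylic acid with an ortho alkyl group, a type that loses CO2 on heating or in acid. The difficulty is one of differentiation and order: four resorcinol oxygens must be told apart, and the ring B carboxyl must end up free next to an ester made from an activated acyl donor. The route rests on C1 of ring B, which is ortho to the C2 oxygen, para to the C4 oxygen and next to the heptyl chain: this is where a 5-heptylresorcinol is brominated, so a bromine can mark the carbon through the assembly and be exchanged for CO2 at the end.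

## Retrosynthetic reasoning

15 ⇒ 14. The two benzyl–oxygen bonds are cut first. Benzyl ethers serve for both phenols because catalytic hydrogenolysis is neutral and runs at room temperature, so neither the aryl ester nor the decarboxylation-prone acid of ring B is endangered. The forward step only has to cleave two O–CH2 bonds.

14 ⇒ 11 + 12. The bond between C1 of ring B and its carboxyl carbon is cut, leaving the aryl bromide 11 and carbon dioxide 12. Cutting here before the ester means ring B carries no carboxyl group during the assembly. No benzoate protecting group is needed, the ring B phenol that is acylated is not deactivated by a para carbonyl, and both rings can come from the same resorcinol 1. The forward reaction must reduce the C–Br bond next to an aryl ester and two benzyl ethers and deliver a carboxylate without strong base or nucleophile. A nickel-catalysed cathodic carboxylation meets these demands; halogen–metal exchange would not.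

11 ⇒ 10 + 5. The benzyl–oxygen bond at C3 of the bromophenyl ring is cut to the phenol 10 and benzyl bromide 5. The phenol beside bromine is capped only after the ester is in place, so the acylation itself differentiates the two hydroxyls.

10 ⇒ 8 + 9. The acyl–oxygen bond of the depside is cut to the acid chloride 8 and the bromoresorcinol 9. Acyl substitution is the dependable way to this ester once the doubly ortho-substituted acid is activated as its chloride. The forward step must pick the hydroxyl para to bromine; it has two ring hydrogens as neighbours, whereas the other is flanked by bromine and is the weaker nucleophile.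

9 ⇒ 1. The C4–Br bond is cut. In 1 the positions C4 and C6 are equivalent by symmetry, each ortho to one hydroxyl and para to the other, so electrophilic bromination can give only one monobromide next to the chain. The forward step has to stop at one bromine.

8 ⇒ 7 ⇒ 6. These are functional group changes only: acid chloride from acid 7, and acid from aldehyde 6 by Pinnick oxidation. The aldehyde level is kept as long as possible because the formyl group is what tells the two oxygens of ring A apart.

6 ⇒ 4 + 5 and 4 ⇒ 3. The O–benzyl and O–methyl bonds of ring A are cut in turn. In 3 the hydroxyl ortho to the formyl group is held in a hydrogen bond and the para hydroxyl is free and more acidic. Methylation therefore goes to the para oxygen first, and benzylation takes the remaining one.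

3 ⇒ 1. The aryl–CHO bond is cut. Vilsmeier–Haack formylation of 1, through the iminium salt 2, attacks the same C4 position that bromination uses. Both rings go back to 1, with 5 and 12 as the other building blocks.

## Alternatives that were turned down

Alternative 1: The carbocycle of ring A is opened at its C1–C6 bond, so ring A becomes a linear 3,5,7-trioxotetradecanoyl chain carried as the aryl ester A2 on the 4-hydroxyl of the ring B phenol A3. In the forward direction an amine base and then acid would trigger aldol attack of C2 on the C7 ketone, and dehydration and enolisation would aromatise the ring to the depside A1.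
- For it: the ester is made at an unhindered acyl carbon, ring A needs no protecting groups, and no electrolysis is involved. On the ease of ester formation it is stronger than the chosen route.
- Against it: in A2 the aryl ester is the most electrophilic carbonyl of a polyenolisable chain. Claisen closure of C6 onto C1, attack of the C5 enol oxygen on C1 to a pyrone, and loss of the phenoxide to an acylketene each expel A3 and destroy the depside link. The desired aldol must outrun all three.
- A1 then still needs selective methylation of the one non-chelated ring A hydroxyl and debenzylation, and A2 requires polyanion chain assembly.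
- The chosen route keeps the ester non-enolisable and hindered from the moment it is formed and fixes the methyl ether at step 2.

Alternative 2: The ester is cut at the bond between its oxygen and C4 of ring B, not at the acyl carbon. The hindered ring A acid A6 would be O-arylated by the ring B arylboronic acid A5 in a copper-mediated aerobic (Chan–Lam) coupling to give the fully protected depside A4.
- For it: attack at a shielded acyl carbon is avoided, both halves carry all their carbons before they meet, and there is no choice to make between two hydroxyls. On that last point it is stronger than step 7 of the chosen route.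
- Against it: carboxylates are weak partners in this coupling, and a 2,6-disubstituted one such as A6 more so. Protodeboronation, oxidative loss of boron from A5 and homocoupling of A5 compete.
- A5 is reached only after the ring B carboxyl has been installed and masked and the ring has then been borylated at a C–H bond, and A4 can only be unmasked with acid strong enough to threaten the ring B salicylic acid.
- The chosen route forms the ester by ordinary acyl substitution and ends with a neutral hydrogenolysis; the price is one less certain C–C bond formation.

Alternative 3: Both the aryl–carbonyl bond of ring A and the carbonyl–oxygen bond of the ester are cut at once. The aryl iodide A8, carbon monoxide A9 and the 4-hydroxyl of the ring B phenol A3 would be joined by palladium-catalysed carbonylative coupling to the depside A7.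
- For it: it is the most convergent plan and it is shorter, since the ring A acid is never prepared and A8 is two steps from 1. On step economy it is stronger than the chosen route.
- Against it: A7 carries a methyl ether at C2 of ring A where the target has a hydroxyl. A late chelation-controlled demethylation must then spare the C4 methyl ether and the depside ester.
- A doubly ortho-substituted aroylpalladium, formed from A8 and A9, has to be captured by the electron-poor phenol A3, and A3 itself requires carboxylation of 1 and esterification.
- The chosen route sets methyl against benzyl early through the hydrogen bond in 3, uses carbon dioxide 12 where this one needs the toxic carbon monoxide A9, and never has to protect a ring B carboxyl.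

Key step: step 9

Assumption: of the two hydroxyls of 9, the one para to bromine is taken to react faster with a hindered aroyl chloride, as the less hindered hydroxyl of a 4-bromoresorcinol does with bulky electrophiles.

## Route

Step 1
Reactants: 1 5-heptylresorcinol (5-heptylbenzene-1,3-diol)
Product: 3 2-heptyl-4,6-dihydroxybenzaldehyde, via aryl iminium chloride 2 (not isolated)
Conditions: POCl3, DMF, 0 °C to rt; then H2O, 50 °C
Reagents that add atoms: N,N-dimethylformamide, CN(C)C=O; water, O
Why: Vilsmeier–Haack formylation; the chloroiminium ion should attack C4 of the resorcinol (ortho to one hydroxyl, para to the other), as with other 5-alkylresorcinols, and the iminium salt 2 is hydrolysed on aqueous work-up.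

Step 2
Reactants: 3 2-heptyl-4,6-dihydroxybenzaldehyde
Product: 4 2-heptyl-6-hydroxy-4-methoxybenzaldehyde
Conditions: MeI (1.05 equiv), K2CO3, acetone, rt
Reagents that add atoms: iodomethane, CI
Why: Williamson etherification; the hydroxyl ortho to the formyl group is held in a hydrogen bond, so the more acidic para hydroxyl should be methylated selectively.

Step 3
Reactants: 4 2-heptyl-6-hydroxy-4-methoxybenzaldehyde; 5 benzyl bromide
Product: 6 2-(benzyloxy)-6-heptyl-4-methoxybenzaldehyde
Conditions: K2CO3, DMF, 60 °C
Reagents that add atoms: none
Why: Williamson etherification of the remaining, chelated phenol, which needs a polar aprotic solvent and gentle heating.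

Step 4
Reactants: 6 2-(benzyloxy)-6-heptyl-4-methoxybenzaldehyde
Product: 7 2-(benzyloxy)-6-heptyl-4-methoxybenzoic acid
Conditions: NaClO2, NaH2PO4, 2-methyl-2-butene (excess), t-BuOH/H2O, rt
Reagents that add atoms: sodium chlorite, [Na+].[O-]Cl=O
Why: Pinnick oxidation of a non-enolisable aldehyde; the alkene traps hypochlorous acid so that the electron-rich ring is not chlorinated, and the benzyl and methyl ethers are inert.

Step 5
Reactants: 7 2-(benzyloxy)-6-heptyl-4-methoxybenzoic acid
Product: 8 2-(benzyloxy)-6-heptyl-4-methoxybenzoyl chloride
Conditions: (COCl)2, DMF (cat.), CH2Cl2, 0 °C to rt; concentrated and used crude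
Reagents that add atoms: oxalyl chloride, ClC(=O)C(=O)Cl
Why: Acid chloride formation under chloroiminium catalysis; a 2,6-disubstituted benzoic acid needs this level of activation to acylate a phenol, and the benzyl ether tolerates the short exposure at rt.

Step 6
Reactants: 1 5-heptylresorcinol
Product: 9 4-bromo-5-heptylbenzene-1,3-diol
Conditions: NBS (1.0 equiv, in portions), CH2Cl2, −30 °C to 0 °C
Reagents that add atoms: N-bromosuccinimide, O=C1CCC(=O)N1Br
Why: Electrophilic aromatic bromination; C4 and C6 are equivalent by symmetry and more reactive than C2 between the hydroxyls, and one equivalent at low temperature should hold the reaction at the monobromide.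

Step 7
Reactants: 9 4-bromo-5-heptylbenzene-1,3-diol (1.5 equiv); 8 2-(benzyloxy)-6-heptyl-4-methoxybenzoyl chloride
Product: 10 4-bromo-3-heptyl-5-hydroxyphenyl 2-(benzyloxy)-6-heptyl-4-methoxybenzoate
Conditions: Et3N, DMAP (cat.), CH2Cl2, −20 °C to rt, slow addition of 8
Reagents that add atoms: none
Why: Acylation of a phenol by an acid chloride (nucleophilic acyl substitution); the hydroxyl para to bromine is unhindered and the better nucleophile, the one beside bromine is shielded, and the bulky aroyl group widens the gap while the excess of 9 suppresses the diester.

Step 8
Reactants: 10 4-bromo-3-heptyl-5-hydroxyphenyl 2-(benzyloxy)-6-heptyl-4-methoxybenzoate; 5 benzyl bromide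
Product: 11 3-(benzyloxy)-4-bromo-5-heptylphenyl 2-(benzyloxy)-6-heptyl-4-methoxybenzoate
Conditions: K2CO3, acetone, 50 °C
Reagents that add atoms: none
Why: Williamson etherification of an acidic ortho-bromophenol; the doubly ortho-substituted aryl ester is too shielded for carbonate or phenoxide to attack under these conditions.

Step 9
Reactants: 11 3-(benzyloxy)-4-bromo-5-heptylphenyl 2-(benzyloxy)-6-heptyl-4-methoxybenzoate; 12 carbon dioxide
Product: 14 2-(benzyloxy)-4-[2-(benzyloxy)-6-heptyl-4-methoxybenzoyloxy]-6-heptylbenzoic acid, via magnesium carboxylate 13 (not isolated)
Conditions: CO2 (1 atm), NiBr2(2,2'-bipyridine) (10 mol %), Bu4NBF4, dry DMF, Mg anode, carbon-fibre cathode, undivided cell, cathode held between −1.4 and −1.7 V vs SCE, 20 °C; then 1 M HCl, 0 °C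
Reagents that add atoms: none
Why: At the cathode the divalent nickel of NiBr2(2,2'-bipyridine) is reduced to a zerovalent nickel bipyridine complex, which inserts into the C–Br bond of 11 by oxidative addition. One-electron reduction of the arylnickel bromide gives an aryl complex of monovalent nickel that takes CO2 into the Ni–C bond; a further electron releases the carboxylate and returns zerovalent nickel, and Mg2+ from the dissolving anode holds the carboxylate as the salt 13, which dilute acid converts into 14. The closest known reaction type is the nickel-bipyridine-catalysed electroreductive carboxylation of aryl bromides with CO2 and a sacrificial anode, applied here to a bromide with two ortho substituents. No ring is closed and no stereocentre is formed. The step needs chemoselectivity for C–Br over the aryl ester and the benzyl ethers: the catalyst moves C–Br activation to a potential several tenths of a volt positive of that at which an aryl benzoate accepts an electron, benzyl aryl ethers are not reduced there, and the cell holds neither a base nor a free nucleophile. Site selectivity is not in question, because carbon enters only where the bromine stood, which was fixed in step 6. The ortho benzyloxy and heptyl groups slow the insertion, so the electrolysis is run in dry, CO2-saturated DMF at low current density to keep hydrodebromination behind.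

Step 10
Reactants: 14 2-(benzyloxy)-4-[2-(benzyloxy)-6-heptyl-4-methoxybenzoyloxy]-6-heptylbenzoic acid
Product: 15 2-heptyl-4-(2-heptyl-6-hydroxy-4-methoxybenzoyloxy)-6-hydroxybenzoic acid (CNP0234711.0)
Conditions: H2 (1 atm), Pd/C (10%), EtOAc, rt
Reagents that add atoms: none
Why: Hydrogenolysis of the two aryl benzyl ethers; the aryl ester and the carboxylic acid are not reduced, and the neutral conditions at rt should avoid both ester cleavage and decarboxylation.

## Compound list

1 | 5-heptylresorcinol (5-heptylbenzene-1,3-diol) | CCCCCCCc1cc(O)cc(O)c1 | starting material
2 | [(2-heptyl-4,6-dihydroxyphenyl)methylidene]dimethylammonium chloride | CCCCCCCc1cc(O)cc(O)c1C=[N+](C)C.[Cl-] | intermediate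
3 | 2-heptyl-4,6-dihydroxybenzaldehyde | CCCCCCCc1cc(O)cc(O)c1C=O | intermediate
4 | 2-heptyl-6-hydroxy-4-methoxybenzaldehyde | CCCCCCCc1cc(OC)cc(O)c1C=O | intermediate
5 | benzyl bromide | BrCc1ccccc1 | starting material
6 | 2-(benzyloxy)-6-heptyl-4-methoxybenzaldehyde | CCCCCCCc1cc(OC)cc(OCc2ccccc2)c1C=O | intermediate
7 | 2-(benzyloxy)-6-heptyl-4-methoxybenzoic acid | CCCCCCCc1cc(OC)cc(OCc2ccccc2)c1C(=O)O | intermediate
8 | 2-(benzyloxy)-6-heptyl-4-methoxybenzoyl chloride | CCCCCCCc1cc(OC)cc(OCc2ccccc2)c1C(=O)Cl | intermediate
9 | 4-bromo-5-heptylbenzene-1,3-diol | CCCCCCCc1cc(O)cc(O)c1Br | intermediate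
10 | 4-bromo-3-heptyl-5-hydroxyphenyl 2-(benzyloxy)-6-heptyl-4-methoxybenzoate | CCCCCCCc1cc(OC(=O)c2c(OCc3ccccc3)cc(OC)cc2CCCCCCC)cc(O)c1Br | intermediate
11 | 3-(benzyloxy)-4-bromo-5-heptylphenyl 2-(benzyloxy)-6-heptyl-4-methoxybenzoate | CCCCCCCc1cc(OC(=O)c2c(OCc3ccccc3)cc(OC)cc2CCCCCCC)cc(OCc2ccccc2)c1Br | intermediate
12 | carbon dioxide | O=C=O | starting material
13 | magnesium bis{2-(benzyloxy)-4-[2-(benzyloxy)-6-heptyl-4-methoxybenzoyloxy]-6-heptylbenzoate} | CCCCCCCc1cc(OC(=O)c2c(OCc3ccccc3)cc(OC)cc2CCCCCCC)cc(OCc2ccccc2)c1C(=O)[O-].CCCCCCCc1cc(OC(=O)c2c(OCc3ccccc3)cc(OC)cc2CCCCCCC)cc(OCc2ccccc2)c1C(=O)[O-].[Mg+2] | intermediate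
14 | 2-(benzyloxy)-4-[2-(benzyloxy)-6-heptyl-4-methoxybenzoyloxy]-6-heptylbenzoic acid | CCCCCCCc1cc(OC(=O)c2c(OCc3ccccc3)cc(OC)cc2CCCCCCC)cc(OCc2ccccc2)c1C(=O)O | intermediate
15 | 2-heptyl-4-(2-heptyl-6-hydroxy-4-methoxybenzoyloxy)-6-hydroxybenzoic acid | CCCCCCCc1cc(OC(=O)c2c(O)cc(OC)cc2CCCCCCC)cc(O)c1C(=O)O | target

## Step count and risks

Total step count: 10. Longest linear sequence: 9 steps (steps 1 to 5 and 7 to 10, from 1 to 15); the ring B branch contributes step 6.

Step 9 (key step). The most likely failure is hydrodebromination: the arylnickel intermediate is protonated or abstracts hydrogen before CO2 inserts, because insertion into a nickel–aryl bond with two ortho substituents is slow. A second risk is loss of catalyst through reduction of CO2 at zerovalent nickel to carbonyl complexes when oxidative addition into the electron-rich bromide is slow. A third is reductive cleavage of the aryl ester if the cathode potential drifts negative. The fallback sets out from 11 and exchanges the reductive carboxylation for a palladium carbonylation. With Pd(OAc)2, Xantphos, CO (1 atm), benzyl alcohol and Et3N in toluene at 100 °C, 11 should give benzyl 2-(benzyloxy)-4-[2-(benzyloxy)-6-heptyl-4-methoxybenzoyloxy]-6-heptylbenzoate F1. Hydrogenolysis (H2, Pd/C, EtOAc, rt) then removes all three benzyl groups, and the route is rejoined at 15.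

Step 7. Acylation may occur at the hydroxyl beside bromine or at both hydroxyls. The ortho-bromo hydroxyl is the more acidic one and is ionised first under basic conditions, while the preference for the remote hydroxyl is only kinetic and steric. The fallback sets out from 1 and lets a free hydroxyl direct the bromine, so that no choice between two hydroxyls is needed. Monobenzylation of 1 with 5 (1 equiv, K2CO3, acetone), with separation from unreacted 1 and the dibenzyl ether, should give 3-(benzyloxy)-5-heptylphenol F2. Para-selective bromination with Bu4NBr3 in CH2Cl2/MeOH at rt should give 3-(benzyloxy)-4-bromo-5-heptylphenol F3; the less polar ortho isomer would be removed by chromatography. Acylation of the single hydroxyl of F3 with 8 (Et3N, DMAP, CH2Cl2) rejoins the route at 11.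

Step 6. Over-bromination to the 4,6-dibromide and oxidative darkening of the free resorcinol are likely, because the monobromide is nearly as reactive as 1. The fallback sets out from 1 and tempers the ring as its bis-ether. Exhaustive methylation (MeI, K2CO3, acetone, reflux) should give 1-heptyl-3,5-dimethoxybenzene F4. NBS in MeCN at 0 °C should brominate it once, next to the chain, to 2-bromo-1-heptyl-3,5-dimethoxybenzene F5. BBr3 in CH2Cl2 (−78 °C to rt), followed by aqueous work-up, then cleaves both methyl ethers without touching the aryl bromide, and the route is rejoined at 9.

## Further compounds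

F1 | step 9 | benzyl 2-(benzyloxy)-4-[2-(benzyloxy)-6-heptyl-4-methoxybenzoyloxy]-6-heptylbenzoate | CCCCCCCc1cc(OC(=O)c2c(OCc3ccccc3)cc(OC)cc2CCCCCCC)cc(OCc2ccccc2)c1C(=O)OCc1ccccc1
F2 | step 7 | 3-(benzyloxy)-5-heptylphenol | CCCCCCCc1cc(O)cc(OCc2ccccc2)c1
F3 | step 7 | 3-(benzyloxy)-4-bromo-5-heptylphenol | CCCCCCCc1cc(O)cc(OCc2ccccc2)c1Br
F4 | step 6 | 1-heptyl-3,5-dimethoxybenzene | CCCCCCCc1cc(OC)cc(OC)c1
F5 | step 6 | 2-bromo-1-heptyl-3,5-dimethoxybenzene | CCCCCCCc1cc(OC)cc(OC)c1Br
A1 | alternative 1 | benzyl 4-(2,4-dihydroxy-6-heptylbenzoyloxy)-2-heptyl-6-hydroxybenzoate | CCCCCCCc1cc(O)cc(O)c1C(=O)Oc1cc(O)c(C(=O)OCc2ccccc2)c(CCCCCCC)c1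
A2 | alternative 1 | benzyl 2-heptyl-6-hydroxy-4-(3,5,7-trioxotetradecanoyloxy)benzoate | CCCCCCCC(=O)CC(=O)CC(=O)CC(=O)Oc1cc(O)c(C(=O)OCc2ccccc2)c(CCCCCCC)c1
A3 | alternative 1 | benzyl 2-heptyl-4,6-dihydroxybenzoate | CCCCCCCc1cc(O)cc(O)c1C(=O)OCc1ccccc1
A4 | alternative 2 | tert-butyl 2-heptyl-4-[2-heptyl-4-methoxy-6-(methoxymethoxy)benzoyloxy]-6-(methoxymethoxy)benzoate | CCCCCCCc1cc(OC(=O)c2c(OCOC)cc(OC)cc2CCCCCCC)cc(OCOC)c1C(=O)OC(C)(C)C
A5 | alternative 2 | [4-(tert-butoxycarbonyl)-3-heptyl-5-(methoxymethoxy)phenyl]boronic acid | CCCCCCCc1cc(B(O)O)cc(OCOC)c1C(=O)OC(C)(C)C
A6 | alternative 2 | 2-heptyl-4-methoxy-6-(methoxymethoxy)benzoic acid | CCCCCCCc1cc(OC)cc(OCOC)c1C(=O)O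
A7 | alternative 3 | benzyl 2-heptyl-4-(2-heptyl-4,6-dimethoxybenzoyloxy)-6-hydroxybenzoate | CCCCCCCc1cc(OC)cc(OC)c1C(=O)Oc1cc(O)c(C(=O)OCc2ccccc2)c(CCCCCCC)c1
A8 | alternative 3 | 1-heptyl-2-iodo-3,5-dimethoxybenzene | CCCCCCCc1cc(OC)cc(OC)c1I
A9 | alternative 3 | carbon monoxide | [C-]#[O+]
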